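**Retrosynthetic overview**
1. Tandyukisin D ⇐ late acylation of the axial C6–OH with 3-methylglutaconic anhydride; the β-hydroxy ketone ⇐ C1 methyl ester (methyl ketone, then formaldehyde aldol).
2. C3=C4 alkene ⇐ C4 ketone (enol triflate reduction); sec-butyl and C8 methyl ⇐ hydrogenation of a butenyl group and an exocyclic methylene.
3. Ring B ⇐ type-two carbonyl-ene closure (C6–C7) of an isopropenyl/α-silyloxy-aldehyde pair, set up by conjugate addition–aldol on a ring-A enone.
4. Ring-A enone ⇐ enantioselective Rh-catalysed alkenyl addition that breaks the mirror symmetry of methyl 1-methyl-4-oxocyclohexa-2,5-diene-1-carboxylate (key step).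
5. That dienone ⇐ Birch reductive methylation of methyl benzoate plus bis-allylic oxidation; ring A (the former arene) is formed first, ring B second.

Assumption: the target is (1S,2S,4aR,5S,6R,8R,8aS) with a (2R)-butan-2-yl group and a Z-configured 3-methylglutaconate, as read from the SMILES. Decalin numbering: C1 (quaternary, Me + carbonyl), C2 (sec-butyl), C3, C4, C4a, C5 (OH), C6 (O-acyl), C7, C8 (Me), C8a; β is the face of the C1 methyl. Compounds 5 and 8 (dried and distilled from its aqueous solution) are taken as commercial.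

Step 1
Reactants: 1 methyl benzoate
Product: 3 methyl 1-methylcyclohexa-2,5-diene-1-carboxylate, via potassium ester dienolate 2 (not isolated)
Conditions: K (2.2 equiv), t-BuOH (1 equiv), liquid NH3/THF, −78 °C; then MeI, −78 °C to rt
Reagents that add atoms: iodomethane, CI
Why: Birch reductive alkylation: two-electron reduction and para-protonation give the ester dienolate, which is C-methylated at the ipso carbon; no stereocentre is formed.

Step 2
Reactants: 3 methyl 1-methylcyclohexa-2,5-diene-1-carboxylate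
Product: 4 methyl 1-methyl-4-oxocyclohexa-2,5-diene-1-carboxylate
Conditions: CrO3 (10 mol %), t-BuOOH (4 equiv), CH2Cl2, rt
Reagents that add atoms: tert-butyl hydroperoxide, CC(C)(C)OO
Why: chromium-catalysed allylic C–H oxidation of the only doubly allylic CH2; the quaternary C1 prevents aromatisation, so the achiral cross-conjugated dienone results.

Step 3
Reactants: 4 methyl 1-methyl-4-oxocyclohexa-2,5-diene-1-carboxylate; 5 potassium (Z)-but-2-en-2-yltrifluoroborate
Product: 6 methyl (1R,6R)-6-[(2E)-but-2-en-2-yl]-1-methyl-4-oxocyclohex-2-ene-1-carboxylate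
Conditions: [Rh(cod)2]BF4 (3 mol %), (R)-BINAP (3.3 mol %), Et3N (1.5 equiv), toluene/H2O 10:1, 25–40 °C (5: 1.2 equiv)
Reagents that add atoms: none
Why: Hayashi–Miyaura Rh-catalysed asymmetric 1,4-addition used as an enantiotopic-group-selective desymmetrisation: the (R)-BINAP–Rh–alkenyl accepts one enone π-face type (ligand chosen by analogy with cyclohex-2-enone; use the antipode if the sense is reversed), and only on one of the two C=C bonds is that face anti to the C1 methyl and syn to the flatter, smaller CO2Me, so C6 and the now stereogenic C1 are set together with retention of alkenyl geometry.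

Step 4
Reactants: 6 methyl (1R,6R)-6-[(2E)-but-2-en-2-yl]-1-methyl-4-oxocyclohex-2-ene-1-carboxylate; 7 isopropenylmagnesium bromide; 8 2,2-dimethoxyacetaldehyde
Product: 10 methyl (1S,2R,3R,6R)-6-[(2E)-but-2-en-2-yl]-3-[(1S)-1-hydroxy-2,2-dimethoxyethyl]-1-methyl-4-oxo-2-(prop-1-en-2-yl)cyclohexane-1-carboxylate, via bromomagnesium enolate 9 (not isolated)
Conditions: 7 (1.3 equiv), CuBr·SMe2 (15 mol %), THF, −40 °C; then 8 (2.5 equiv), −78 °C; then H2O
Reagents that add atoms: none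
Why: Cu-catalysed conjugate addition followed by aldol trapping: axial attack on the half-chair with the butenyl group equatorial puts isopropenyl trans to it (cis to the C1 methyl), the enolate reacts trans to the new group, and the Zimmerman–Traxler chair of the cyclic E-enolate gives the anti aldol (carbinol S).

Step 5
Reactants: 10 methyl (1S,2R,3R,6R)-6-[(2E)-but-2-en-2-yl]-3-[(1S)-1-hydroxy-2,2-dimethoxyethyl]-1-methyl-4-oxo-2-(prop-1-en-2-yl)cyclohexane-1-carboxylate
Product: 13 methyl (1S,2R,3R,6R)-6-[(2E)-but-2-en-2-yl]-1-methyl-4-oxo-3-[(1S)-2-oxo-1-(triethylsilyloxy)ethyl]-2-(prop-1-en-2-yl)cyclohexane-1-carboxylate, via triethylsilyl ether acetal 11 (not isolated), via collidinium triflate adduct 12 (not isolated)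
Conditions: Et3SiOTf (3.5 equiv), 2,4,6-collidine (5 equiv), CH2Cl2, −40 to 0 °C; then H2O, 0 °C to rt
Reagents that add atoms: triethylsilyl trifluoromethanesulfonate, CC[Si](CC)(CC)OS(=O)(=O)C(F)(F)F; water, O
Why: silyl triflate with a hindered pyridine silylates the β-hydroxyl and converts the dimethyl acetal into a collidinium salt that water hydrolyses to the aldehyde without protic acid, so the aldol unit neither eliminates nor cleaves and no stereocentre changes.

Step 6
Reactants: 13 methyl (1S,2R,3R,6R)-6-[(2E)-but-2-en-2-yl]-1-methyl-4-oxo-3-[(1S)-2-oxo-1-(triethylsilyloxy)ethyl]-2-(prop-1-en-2-yl)cyclohexane-1-carboxylate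
Product: 14 methyl 2α-[(2E)-but-2-en-2-yl]-6β-hydroxy-1β-methyl-8-methylidene-4-oxo-5β-(triethylsilyloxy)decahydronaphthalene-1α-carboxylate (trans-fused; 4aβ-H/8aα-H)
Conditions: Me2AlCl (2.2 equiv), CH2Cl2, −78 to −20 °C; then H2O/aq. NaHCO3
Reagents that add atoms: none
Why: Lewis-acid type-two intramolecular carbonyl-ene reaction: the chair transition state with both ring-A arms equatorial gives the trans-fused ring B, and concerted hydrogen transfer from the allylic methyl needs the carbonyl oxygen axial, which sets the axial 6β-OH cis to the 5β-oxygen.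

Step 7
Reactants: 14 methyl 2α-[(2E)-but-2-en-2-yl]-6β-hydroxy-1β-methyl-8-methylidene-4-oxo-5β-(triethylsilyloxy)decahydronaphthalene-1α-carboxylate
Product: 15 methyl 2α-[(2E)-but-2-en-2-yl]-6β-hydroxy-1β,8α-dimethyl-4-oxo-5β-(triethylsilyloxy)decahydronaphthalene-1α-carboxylate (trans-fused)
Conditions: [Rh(nbd)(dppb)]BF4 (5 mol %), H2 (60 bar), CH2Cl2, 25 °C
Reagents that add atoms: none
Why: hydroxyl-directed homogeneous hydrogenation: the cationic rhodium binds the axial 6β-OH and delivers H2 to the β face of the exocyclic alkene, giving the equatorial 8α-methyl, while the unfunctionalised trisubstituted butenyl alkene is not reduced by this catalyst.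

Step 8
Reactants: 15 methyl 2α-[(2E)-but-2-en-2-yl]-6β-hydroxy-1β,8α-dimethyl-4-oxo-5β-(triethylsilyloxy)decahydronaphthalene-1α-carboxylate
Product: 16 methyl 2α-[(2R)-butan-2-yl]-6β-hydroxy-1β,8α-dimethyl-4-oxo-5β-(triethylsilyloxy)decahydronaphthalene-1α-carboxylate (trans-fused)
Conditions: [Ir(cod)(L)][B(C6H3(CF3)2)4] (2 mol %), L = 7-(di-tert-butylphosphinooxy)-2-phenyl-6,7-dihydro-5H-cyclopenta[b]pyridine (enantiomer selected for the R centre), H2 (50 bar), CH2Cl2, 25 °C
Reagents that add atoms: none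
Why: iridium N,P-ligand asymmetric hydrogenation of an unfunctionalised trialkyl-substituted alkene: catalyst-controlled face selection on the (E)-2-alkylbut-2-ene unit sets the (R) side-chain centre, and the ketone, ester and silyl ether are inert.

Step 9
Reactants: 16 methyl 2α-[(2R)-butan-2-yl]-6β-hydroxy-1β,8α-dimethyl-4-oxo-5β-(triethylsilyloxy)decahydronaphthalene-1α-carboxylate
Product: 18 methyl 2α-[(2R)-butan-2-yl]-6β-hydroxy-1β,8α-dimethyl-5β-(triethylsilyloxy)-4-(trifluoromethylsulfonyloxy)-1,2,4a,5,6,7,8,8a-octahydronaphthalene-1α-carboxylate, via dipotassium enolate alkoxide 17 (not isolated)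
Conditions: KN(SiMe3)2 (2.2 equiv), THF, −78 °C; PhNTf2 (1.1 equiv), −78 to −30 °C; then H2O
Reagents that add atoms: N-phenylbis(trifluoromethanesulfonimide), O=S(=O)(N(c1ccccc1)S(=O)(=O)C(F)(F)F)C(F)(F)F
Why: kinetic enolate O-triflation: the base removes the secondary C3 proton and not the tertiary ring-fusion C4a proton, so the C3=C4 enol triflate forms; the second equivalent only holds the C6 hydroxyl as its alkoxide.

Step 10
Reactants: 18 methyl 2α-[(2R)-butan-2-yl]-6β-hydroxy-1β,8α-dimethyl-5β-(triethylsilyloxy)-4-(trifluoromethylsulfonyloxy)-1,2,4a,5,6,7,8,8a-octahydronaphthalene-1α-carboxylate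
Product: 19 methyl 2α-[(2R)-butan-2-yl]-6β-hydroxy-1β,8α-dimethyl-5β-(triethylsilyloxy)-1,2,4a,5,6,7,8,8a-octahydronaphthalene-1α-carboxylate
Conditions: Pd(OAc)2 (5 mol %), PPh3 (10 mol %), HCO2H (2 equiv), n-Bu3N (3 equiv), DMF, 60 °C
Reagents that add atoms: none
Why: Pd-catalysed formate reduction of a vinyl triflate (oxidative addition, formate exchange, decarboxylation, reductive elimination) leaves the alkene at C3=C4 as in the target.

Step 11
Reactants: 19 methyl 2α-[(2R)-butan-2-yl]-6β-hydroxy-1β,8α-dimethyl-5β-(triethylsilyloxy)-1,2,4a,5,6,7,8,8a-octahydronaphthalene-1α-carboxylate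
Product: 22 1-[2α-((2R)-butan-2-yl)-6β-hydroxy-1β,8α-dimethyl-5β-(triethylsilyloxy)-1,2,4a,5,6,7,8,8a-octahydronaphthalen-1α-yl]ethan-1-one, via dilithium silyl enolate 20 (not isolated), via silylmethyl ketone 21 (not isolated)
Conditions: Me3SiCH2Li (4 equiv), pentane/THF, 0 °C to rt; then MeOH, rt
Reagents that add atoms: (trimethylsilyl)methyllithium, [Li]C[Si](C)(C)C
Why: acyl substitution of the ester by Me3SiCH2Li gives an α-silyl ketone that is at once deprotonated to its enolate, which blocks a second addition; methanolysis then cleaves the C–Si bond to leave the methyl ketone.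

Step 12
Reactants: 22 1-[2α-((2R)-butan-2-yl)-6β-hydroxy-1β,8α-dimethyl-5β-(triethylsilyloxy)-1,2,4a,5,6,7,8,8a-octahydronaphthalen-1α-yl]ethan-1-one
Product: 24 1-[2α-((2R)-butan-2-yl)-6β-hydroxy-1β,8α-dimethyl-5β-(triethylsilyloxy)-1,2,4a,5,6,7,8,8a-octahydronaphthalen-1α-yl]-3-hydroxypropan-1-one, via dilithium enolate alkoxide 23 (not isolated)
Conditions: LiN(i-Pr)2 (2.5 equiv), THF, −78 °C; CH2O (gas from cracked paraformaldehyde), −78 °C; then H2O
Reagents that add atoms: formaldehyde, C=O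
Why: crossed aldol (hydroxymethylation) of the only possible enolate, since the other α-carbon is the quaternary C1; the C6 alkoxide adds formaldehyde only reversibly.

Step 13
Reactants: 24 1-[2α-((2R)-butan-2-yl)-6β-hydroxy-1β,8α-dimethyl-5β-(triethylsilyloxy)-1,2,4a,5,6,7,8,8a-octahydronaphthalen-1α-yl]-3-hydroxypropan-1-one
Product: 25 1-[2α-((2R)-butan-2-yl)-6β-hydroxy-1β,8α-dimethyl-5β-(triethylsilyloxy)-1,2,4a,5,6,7,8,8a-octahydronaphthalen-1α-yl]-3-(tert-butyldimethylsilyloxy)propan-1-one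
Conditions: t-BuMe2SiCl (1.1 equiv), imidazole, CH2Cl2, 0 °C
Reagents that add atoms: tert-butyldimethylsilyl chloride, CC(C)(C)[Si](C)(C)Cl
Why: silylation selective for the primary alcohol over the hindered axial secondary C6–OH, which stays free for the acylation.

Step 14
Reactants: 26 3-methylglutaconic acid (E/Z mixture)
Product: 27 3-methylglutaconic anhydride (4-methyl-2H-pyran-2,6(3H)-dione)
Conditions: Ac2O, 60 °C; evaporate
Reagents that add atoms: none
Why: dehydrative cyclisation to the six-membered anhydride, whose ring can only hold the Z alkene, so both acid isomers converge on it.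

Step 15
Reactants: 25 1-[2α-((2R)-butan-2-yl)-6β-hydroxy-1β,8α-dimethyl-5β-(triethylsilyloxy)-1,2,4a,5,6,7,8,8a-octahydronaphthalen-1α-yl]-3-(tert-butyldimethylsilyloxy)propan-1-one; 27 3-methylglutaconic anhydride
Product: 28 (2Z)-5-[[2α-((2R)-butan-2-yl)-1α-(3-(tert-butyldimethylsilyloxy)propanoyl)-1β,8α-dimethyl-5β-(triethylsilyloxy)-1,2,4a,5,6,7,8,8a-octahydronaphthalen-6β-yl]oxy]-3-methyl-5-oxopent-2-enoic acid
Conditions: 27 (3 equiv), toluene, 50 °C
Reagents that add atoms: none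
Why: alcoholysis of the unsymmetrical cyclic anhydride at its non-conjugated, more electrophilic carbonyl gives the CH2-side ester and the free conjugated acid with Z geometry fixed by the ring; base-free conditions avoid alkene isomerisation.

Step 16
Reactants: 28 (2Z)-5-[[2α-((2R)-butan-2-yl)-1α-(3-(tert-butyldimethylsilyloxy)propanoyl)-1β,8α-dimethyl-5β-(triethylsilyloxy)-1,2,4a,5,6,7,8,8a-octahydronaphthalen-6β-yl]oxy]-3-methyl-5-oxopent-2-enoic acid
Product: 29 Tandyukisin D
Conditions: HF·pyridine, pyridine, THF, 0 °C to rt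
Reagents that add atoms: none
Why: fluoride desilylation under buffered, mildly acidic conditions removes both silyl ethers without acyl migration in the cis-hydroxy ester or dehydration of the β-hydroxy ketone.

**Compound list**
1 | methyl benzoate | COC(=O)c1ccccc1 | starting material
2 | potassium ester dienolate (potassium 1-[methoxy(oxido)methylidene]cyclohexa-2,5-diene) | COC([O-])=C1C=CCC=C1.[K+] | intermediate
3 | methyl 1-methylcyclohexa-2,5-diene-1-carboxylate | COC(=O)C1(C)C=CCC=C1 | intermediate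
4 | methyl 1-methyl-4-oxocyclohexa-2,5-diene-1-carboxylate | COC(=O)C1(C)C=CC(=O)C=C1 | intermediate
5 | potassium (Z)-but-2-en-2-yltrifluoroborate | C/C=C(\C)[B-](F)(F)F.[K+] | starting material
6 | methyl (1R,6R)-6-[(2E)-but-2-en-2-yl]-1-methyl-4-oxocyclohex-2-ene-1-carboxylate (butenyl cis to CO2Me) | C/C=C(\C)[C@H]1CC(=O)C=C[C@@]1(C)C(=O)OC | intermediate
7 | isopropenylmagnesium bromide | CC(=C)[Mg]Br | starting material
8 | 2,2-dimethoxyacetaldehyde | COC(OC)C=O | starting material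
9 | bromomagnesium C3–C4 enolate of methyl (1S,2R,6R)-6-[(2E)-but-2-en-2-yl]-1-methyl-4-oxo-2-(prop-1-en-2-yl)cyclohexane-1-carboxylate | C/C=C(\C)[C@H]1CC(O[Mg]Br)=C[C@H](C(C)=C)[C@@]1(C)C(=O)OC | intermediate
10 | methyl (1S,2R,3R,6R)-6-[(2E)-but-2-en-2-yl]-3-[(1S)-1-hydroxy-2,2-dimethoxyethyl]-1-methyl-4-oxo-2-(prop-1-en-2-yl)cyclohexane-1-carboxylate | C/C=C(\C)[C@H]1CC(=O)[C@@H]([C@H](O)C(OC)OC)[C@H](C(C)=C)[C@@]1(C)C(=O)OC | intermediate
11 | methyl (1S,2R,3R,6R)-6-[(2E)-but-2-en-2-yl]-3-[(1S)-2,2-dimethoxy-1-(triethylsilyloxy)ethyl]-1-methyl-4-oxo-2-(prop-1-en-2-yl)cyclohexane-1-carboxylate | C/C=C(\C)[C@H]1CC(=O)[C@@H]([C@H](O[Si](CC)(CC)CC)C(OC)OC)[C@H](C(C)=C)[C@@]1(C)C(=O)OC | intermediate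
12 | collidinium triflate adduct of 11 (one acetal OMe replaced by N-bound 2,4,6-trimethylpyridinium; epimers at that carbon) | C/C=C(\C)[C@H]1CC(=O)[C@@H]([C@H](O[Si](CC)(CC)CC)C(OC)[n+]2c(C)cc(C)cc2C)[C@H](C(C)=C)[C@@]1(C)C(=O)OC.[O-]S(=O)(=O)C(F)(F)F | intermediate
13 | methyl (1S,2R,3R,6R)-6-[(2E)-but-2-en-2-yl]-1-methyl-4-oxo-3-[(1S)-2-oxo-1-(triethylsilyloxy)ethyl]-2-(prop-1-en-2-yl)cyclohexane-1-carboxylate | C/C=C(\C)[C@H]1CC(=O)[C@@H]([C@H](O[Si](CC)(CC)CC)C=O)[C@H](C(C)=C)[C@@]1(C)C(=O)OC | intermediate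
14 | methyl 2α-[(2E)-but-2-en-2-yl]-6β-hydroxy-1β-methyl-8-methylidene-4-oxo-5β-(triethylsilyloxy)decahydronaphthalene-1α-carboxylate (trans-fused; 4aβ-H/8aα-H) | C/C=C(\C)[C@H]1CC(=O)[C@H]2[C@H](O[Si](CC)(CC)CC)[C@H](O)CC(=C)[C@@H]2[C@@]1(C)C(=O)OC | intermediate
15 | methyl 2α-[(2E)-but-2-en-2-yl]-6β-hydroxy-1β,8α-dimethyl-4-oxo-5β-(triethylsilyloxy)decahydronaphthalene-1α-carboxylate (trans-fused) | C/C=C(\C)[C@H]1CC(=O)[C@H]2[C@H](O[Si](CC)(CC)CC)[C@H](O)C[C@@H](C)[C@@H]2[C@@]1(C)C(=O)OC | intermediate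
16 | methyl 2α-[(2R)-butan-2-yl]-6β-hydroxy-1β,8α-dimethyl-4-oxo-5β-(triethylsilyloxy)decahydronaphthalene-1α-carboxylate (trans-fused) | CC[C@@H](C)[C@H]1CC(=O)[C@H]2[C@H](O[Si](CC)(CC)CC)[C@H](O)C[C@@H](C)[C@@H]2[C@@]1(C)C(=O)OC | intermediate
17 | dipotassium C3–C4 enolate / C6 alkoxide of 16 | CC[C@@H](C)[C@H]1C=C([O-])[C@H]2[C@H](O[Si](CC)(CC)CC)[C@H]([O-])C[C@@H](C)[C@@H]2[C@@]1(C)C(=O)OC.[K+].[K+] | intermediate
18 | methyl 2α-[(2R)-butan-2-yl]-6β-hydroxy-1β,8α-dimethyl-5β-(triethylsilyloxy)-4-(trifluoromethylsulfonyloxy)-1,2,4a,5,6,7,8,8a-octahydronaphthalene-1α-carboxylate | CC[C@@H](C)[C@H]1C=C(OS(=O)(=O)C(F)(F)F)[C@H]2[C@H](O[Si](CC)(CC)CC)[C@H](O)C[C@@H](C)[C@@H]2[C@@]1(C)C(=O)OC | intermediate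
19 | methyl 2α-[(2R)-butan-2-yl]-6β-hydroxy-1β,8α-dimethyl-5β-(triethylsilyloxy)-1,2,4a,5,6,7,8,8a-octahydronaphthalene-1α-carboxylate | CC[C@@H](C)[C@H]1C=C[C@H]2[C@H](O[Si](CC)(CC)CC)[C@H](O)C[C@@H](C)[C@@H]2[C@@]1(C)C(=O)OC | intermediate
20 | dilithium enolate / C6 alkoxide of the α-(trimethylsilyl)methyl ketone 21 | CC[C@@H](C)[C@H]1C=C[C@H]2[C@H](O[Si](CC)(CC)CC)[C@H]([O-])C[C@@H](C)[C@@H]2[C@@]1(C)C([O-])=C[Si](C)(C)C.[Li+].[Li+] | intermediate
21 | 1-[decalin as in 19]-2-(trimethylsilyl)ethan-1-one (C1 CO2Me of 19 replaced by C(=O)CH2SiMe3) | CC[C@@H](C)[C@H]1C=C[C@H]2[C@H](O[Si](CC)(CC)CC)[C@H](O)C[C@@H](C)[C@@H]2[C@@]1(C)C(=O)C[Si](C)(C)C | intermediate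
22 | 1-[2α-((2R)-butan-2-yl)-6β-hydroxy-1β,8α-dimethyl-5β-(triethylsilyloxy)-1,2,4a,5,6,7,8,8a-octahydronaphthalen-1α-yl]ethan-1-one | CC[C@@H](C)[C@H]1C=C[C@H]2[C@H](O[Si](CC)(CC)CC)[C@H](O)C[C@@H](C)[C@@H]2[C@@]1(C)C(C)=O | intermediate
23 | dilithium methyl-ketone enolate / C6 alkoxide of 22 | CC[C@@H](C)[C@H]1C=C[C@H]2[C@H](O[Si](CC)(CC)CC)[C@H]([O-])C[C@@H](C)[C@@H]2[C@@]1(C)C([O-])=C.[Li+].[Li+] | intermediate
24 | 1-[2α-((2R)-butan-2-yl)-6β-hydroxy-1β,8α-dimethyl-5β-(triethylsilyloxy)-1,2,4a,5,6,7,8,8a-octahydronaphthalen-1α-yl]-3-hydroxypropan-1-one | CC[C@@H](C)[C@H]1C=C[C@H]2[C@H](O[Si](CC)(CC)CC)[C@H](O)C[C@@H](C)[C@@H]2[C@@]1(C)C(=O)CCO | intermediate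
25 | 3-(tert-butyldimethylsilyloxy) ether of 24 (primary OH silylated, 6β-OH free) | CC[C@@H](C)[C@H]1C=C[C@H]2[C@H](O[Si](CC)(CC)CC)[C@H](O)C[C@@H](C)[C@@H]2[C@@]1(C)C(=O)CCO[Si](C)(C)C(C)(C)C | intermediate
26 | 3-methylglutaconic acid (E/Z mixture) | CC(CC(=O)O)=CC(=O)O | starting material
27 | 3-methylglutaconic anhydride (4-methyl-2H-pyran-2,6(3H)-dione) | CC1=CC(=O)OC(=O)C1 | intermediate
28 | 5-O-triethylsilyl, side-chain O-tert-butyldimethylsilyl ether of Tandyukisin D | CC[C@@H](C)[C@H]1C=C[C@H]2[C@H](O[Si](CC)(CC)CC)[C@H](OC(=O)C/C(C)=C\C(=O)O)C[C@@H](C)[C@@H]2[C@@]1(C)C(=O)CCO[Si](C)(C)C(C)(C)C | intermediate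
29 | Tandyukisin D: (1S,2S,4aR,5S,6R,8R,8aS)-2-[(2R)-butan-2-yl]-5-hydroxy-1-(3-hydroxypropanoyl)-1,8-dimethyl-1,2,4a,5,6,7,8,8a-octahydronaphthalen-6-yl hydrogen (2Z)-3-methylpent-2-enedioate (ester at C5 of the diacid) | CC[C@@H](C)[C@H]1C=C[C@H]2[C@H](O)[C@H](OC(=O)C/C(C)=C\C(=O)O)C[C@@H](C)[C@@H]2[C@@]1(C)C(=O)CCO | target

**Step count**
Total: 16 steps. Longest linear sequence: 15 (steps 1–13, 15, 16 from methyl benzoate); step 14 is a one-step side branch.

**Three steps most likely to fail**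

Step 3. The face preference (CH3 against CO2Me) that couples to the catalyst's enantioface choice is untested. A weak or reversed preference would give the diastereomer with the butenyl group cis to the C1 methyl. The fallback sets out from 4 and returns at 10 by exchanging the order of the two alkenyl transfers, so that the opposite face preference is used. The same [Rh(cod)2]BF4/(R)-BINAP system transfers isopropenyl from CH2=C(CH3)BF3K to the face syn to CH3, giving methyl (1S,6R)-1-methyl-4-oxo-6-(prop-1-en-2-yl)cyclohex-2-ene-1-carboxylate F1. Its kinetic cross-conjugated lithium enolate (LiN(i-Pr)2, THF, −78 °C) undergoes the anti aldol with 8 trans to the isopropenyl group, giving methyl (1S,5R,6R)-5-[(1S)-1-hydroxy-2,2-dimethoxyethyl]-1-methyl-4-oxo-6-(prop-1-en-2-yl)cyclohex-2-ene-1-carboxylate F2. A second Rh/(R)-BINAP addition, now of 5, is delivered axially anti to the axial C1 methyl and trans to isopropenyl; aqueous protonation gives 10.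

Step 6. A Lewis-acid ene reaction can leak into a stepwise cationic closure, which would give the equatorial C6 alcohol.

Step 11. The C1 ester is neopentyl and flanked by three substituents, so carbonyl addition may stall. The fallback sets out from 19 and returns at 22; it attacks the unhindered O–CH3 carbon instead of the carbonyl. LiI in refluxing EtOAc cleaves the methyl ester by SN2 to give 2α-[(2R)-butan-2-yl]-6β-hydroxy-1β,8α-dimethyl-5β-(triethylsilyloxy)-1,2,4a,5,6,7,8,8a-octahydronaphthalene-1α-carboxylic acid F3. MeLi (5 equiv, Et2O, 0 °C to rt, Me3SiCl quench, then H2O) converts its lithium carboxylate through the stable gem-diolate into methyl ketone 22.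

**Further compounds**
F1 | step 3 | methyl (1S,6R)-1-methyl-4-oxo-6-(prop-1-en-2-yl)cyclohex-2-ene-1-carboxylate | C1=CC(=O)C[C@H](C(C)=C)[C@@]1(C)C(=O)OC
F2 | step 3 | methyl (1S,5R,6R)-5-[(1S)-1-hydroxy-2,2-dimethoxyethyl]-1-methyl-4-oxo-6-(prop-1-en-2-yl)cyclohex-2-ene-1-carboxylate | C1=CC(=O)[C@@H]([C@H](O)C(OC)OC)[C@H](C(C)=C)[C@@]1(C)C(=O)OC
F3 | step 11 | 2α-[(2R)-butan-2-yl]-6β-hydroxy-1β,8α-dimethyl-5β-(triethylsilyloxy)-1,2,4a,5,6,7,8,8a-octahydronaphthalene-1α-carboxylic acid | CC[C@@H](C)[C@H]1C=C[C@H]2[C@H](O[Si](CC)(CC)CC)[C@H](O)C[C@@H](C)[C@@H]2[C@@]1(C)C(=O)O
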